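The runs are simulated for an exercise; scatter was added.

A curve of E that flattens looks like a balance reached, and that reading misleads if E is in fact being lost. Before I settle the charge of the alpha run, I want the fraction of the charged E still left at the end, not the amount made.

| flask | L | G | E | time |
|---|---|---|---|---|
| theta | 0.300 M | 0.330 M |  |  |
| gamma | 0.150 M | 0.180 M |  |  |
| zeta | 0.900 M | 0.330 M |  |  |
| alpha | 0.300 M | 0.330 M | 0.0900 M | 13 min |

| run | time / min | [E] / M |
|---|---|---|
| theta run | 0.52 | 0.0108 |
| theta run | 0.99 | 0.0138 |
| theta run | 1.9 | 0.0277 |
| theta run | 3.6 | 0.0473 |
| theta run | 6.8 | 0.0675 |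
| theta run | 13 | 0.0816 |
| gamma run | 0.52 | 0.0014 |
| gamma run | 0.99 | 0.0056 |
| gamma run | 1.9 | 0.0096 |
| gamma run | 3.6 | 0.0218 |
| gamma run | 6.8 | 0.0278 |
| gamma run | 13 | 0.0407 |
| zeta run | 0.52 | 0.0260 |
| zeta run | 0.99 | 0.0461 |
| zeta run | 1.9 | 0.0757 |
| zeta run | 3.6 | 0.1152 |
| zeta run | 6.8 | 0.1601 |
| zeta run | 13 | 0.1940 |

(readings scatter by 0.002 M)

- Overall: L + G -> E.
- Constant volume, constant temperature.
- What is held in complexes is read along with the free species.
- An order is taken over about fifteen percent of the charge, up and down.
- A share of E counts the E that was charged too.

* the exponent of [G] in the starting rate at the charge of the theta run (at the point where two percent of the L have become E)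
* the exponent of [L] in the starting rate at the charge of the theta run (at the point where two percent of the L have become E) (one fixed amount of E, the same in the runs compared)
* E in the alpha run at 13 min, as a share of the L charged

The theta run is the alpha run without the charged E, so I reckon there. Between its last two readings E climbs at 0.00227 M min⁻¹, and it stands near 0.0746 M at 9.90 min. The reading at 1.9 min gives an average rate of 0.0146 M min⁻¹ so far, and undoing the fractions of L and G used at half that E gives a starting rate of 0.0160 M min⁻¹, a figure that carries the scatter of that reading. I scale it by the fractions of L and G left after the E of the late stretch. The shortfall against the climb then gives a first loss of 0.0940 min⁻¹. That is too high, since E already lost has also used its L and G. Over the area under the curve, 0.495 M·min, the first figure means 0.0465 M lost. Counting that gives 0.0503 min⁻¹, which I take as the low side, since the amount lost was reckoned with the high figure.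

I commit to the middle, 0.0721 min⁻¹: the loss constant, the fraction of the E present that goes each minute, as read late in the theta run. Held at that figure over the alpha run, it keeps 39.1% of the charged E. Adding that to the last theta reading gives 38.9% of the L, so I leave the charge as it stands.

The forecast gives 0.9 for G, 0.92 for L and 43%, higher than my share, on the ground that “treating it as reversible with K≈1.8 gives a net gain of about 0.04 M”.

The alpha run gives 38.5%, the exponent of G comes to 0.56 and that of L to 0.98, with the association of G to G2 moving the readings by 6.8 scatter units.

    L + G → E (0.7320 L mol⁻¹ min⁻¹)
    E + G → J (1.074 L mol⁻¹ min⁻¹)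
    2 G ⇌ G2, settled at all times (8.980 L mol⁻¹)
    L + G ⇌ LG, settled at all times (1.800 L mol⁻¹)

The alpha run kept 37.8% of its charged E, if the theta reading stands for what it made. Scaling the loss constant by G left, the gamma run has 0.0412 min⁻¹, which forecasts a late climb of 0.00239 M min⁻¹; its readings climb 0.00208 M min⁻¹.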